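**Strategy.** Ring B of the drimane core (drimane numbering) is disconnected across its two opposite bonds, C5–C10 and C7–C8. The key step exploits C6 of ring B, flanked by C5 and C7, as a ketone carbon whose two α-carbons act in turn as nucleophiles, and the C3 oxygen of ring A as an internal ester leaving group. A base-mediated Michael–Claisen cascade of a seven-membered unsaturated lactone (C3–O–C8(=O)–C9=C10) bearing the C4–C7 keto side chain closes rings A and B in one operation; the lactone bridge relays the C3 carbinol configuration to the quaternary C10 and then opens. The C6 oxygen is removed by carbonyl transposition, and C9, C8 and C3 are set on the rigid decalin.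

Key step: step 6

Remark: all bicyclic compounds are named on the drimane skeleton (ring A: C1–C5 and C10; ring B: C5–C10; C11 on C9, C12 on C8, C13 and C14 on C4, C15 on C10). α and β are the faces of the decalin, β being the face of the C15 methyl group. The same carbon numbers are used for the corresponding atoms of the acyclic and lactone precursors. Compounds 1, 3, 17 and 19 are taken as commercially available; any Z isomer in 3 is harmless because the alkene geometry is equilibrated in step 4.

Step 1
Reactants: 1 2,2-dimethylpent-4-enoic acid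
Product: 2 3,3-dimethylhex-5-en-2-one
Conditions: MeLi (2.2 equiv), Et2O, 0 °C → 25 °C; then aq. HCl
Reagents that add atoms: methyllithium, [Li]C
Why: A carboxylic acid is converted into its methyl ketone by an organolithium because the dilithium gem-diolate formed after the second equivalent resists further addition until work-up; no stereocenter is formed.

Step 2
Reactants: 2 3,3-dimethylhex-5-en-2-one; 3 methyl (2E)-4-bromo-3-methylbut-2-enoate
Product: 4 methyl (2E)-3,7,7-trimethyl-6-oxodeca-2,9-dienoate
Conditions: LiN(i-Pr)2, THF, −78 °C; then 3, DMPU, −78 → −20 °C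
Reagents that add atoms: none
Why: Ketone 2 can enolize only at its acetyl methyl group (the other α-carbon is quaternary), so one lithium enolate forms and is alkylated by the allylic bromide in an SN2 enolate alkylation, the β-methyl group of 3 disfavouring conjugate addition.

Step 3
Reactants: 4 methyl (2E)-3,7,7-trimethyl-6-oxodeca-2,9-dienoate
Product: 5 methyl (2E,6R)-6-hydroxy-3,7,7-trimethyldeca-2,9-dienoate
Conditions: (S)-1-methyl-3,3-diphenyltetrahydro-1H,3H-pyrrolo[1,2-c][1,3,2]oxazaborole (0.2 equiv), catecholborane, toluene, −40 °C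
Reagents that add atoms: none
Why: In this Corey–Bakshi–Shibata reduction the tert-alkyl group is the large substituent of the ketone, as in tert-butyl methyl ketone, so the (S)-oxazaborolidine should give the (R)-carbinol, while the ester and both alkenes are untouched at low temperature.

Step 4
Reactants: 5 methyl (2E,6R)-6-hydroxy-3,7,7-trimethyldeca-2,9-dienoate
Product: 6 (7R)-4-methyl-7-(2-methylpent-4-en-2-yl)-6,7-dihydrooxepin-2(5H)-one
Conditions: KOt-Bu (0.3 equiv), toluene (0.005 M), 4 Å molecular sieves, 90 °C
Reagents that add atoms: none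
Why: Under catalytic alkoxide the E and Z enoates interconvert (reversible oxa-Michael addition of the alkoxide and γ-deprotonation), only the Z isomer can undergo intramolecular transesterification to the seven-membered lactone, and removal of methanol drives this lactonization without touching the carbinol stereocenter.

Step 5
Reactants: 6 (7R)-4-methyl-7-(2-methylpent-4-en-2-yl)-6,7-dihydrooxepin-2(5H)-one
Product: 7 (7R)-4-methyl-7-(2-methyl-4-oxopentan-2-yl)-6,7-dihydrooxepin-2(5H)-one
Conditions: PdCl2 (0.1 equiv), CuCl, O2 (1 atm), DMF/H2O, 25 °C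
Reagents that add atoms: water, O
Why: The Tsuji–Wacker oxidation converts the monosubstituted terminal alkene into the methyl ketone (C6, C7) with Markovnikov selectivity, whereas the trisubstituted, electron-poor lactone alkene does not react.

Step 6
Reactants: 7 (7R)-4-methyl-7-(2-methyl-4-oxopentan-2-yl)-6,7-dihydrooxepin-2(5H)-one
Product: 9 3α-hydroxy-11,12-dinor-5β-drimane-6,8-dione, via bridged keto lactone 8 (not isolated)
Conditions: KOt-Bu (2.2 equiv), t-BuOH/THF (0.01 M), 0 → 50 °C; then aq. HCl, 0 °C
Reagents that add atoms: none
Why: Under equilibrating alkoxide conditions the C5 enolate of the methyl ketone adds to C10, the β-carbon of the unsaturated lactone (intramolecular Michael addition), and the methyl-ketone enolate (C7) of the bridged adduct 8 then attacks the lactone carbonyl C8 and expels the C3 alkoxide (Dieckmann-type Claisen condensation), the 1,3-diketone enolate being the thermodynamic sink. The closest known reaction type is the consecutive Michael–Claisen synthesis of cyclohexane-1,3-diones from methyl ketones and α,β-unsaturated esters, here run intramolecularly in both stages. Ring A closes 6-exo-trig at the enoate β-carbon and ring B closes 6-exo-trig at the ester carbonyl. C10 is controlled by the lactone: the three-atom bridge O–C8–C9 can span C3 and C10 of the new ring A only when C9 and the C3 oxygen are cis, so the (R)-carbinol center fixes the quaternary center, its methyl group trans to the C3 oxygen (hence the later oxidation and reduction at C3). C5 emerges cis-fused because the acetyl group must sit on the side of the bridge to reach C8, and is corrected by enolization in step 7. The step needs the Michael closure to precede direct acyl transfer from the lactone to the C7 enolate; this should be secured by the six-membered closure (helped by the C4 gem-dimethyl group) competing against a seven-membered, ring-expanding transition state, and by reversible enolization.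

Step 7
Reactants: 9 3α-hydroxy-11,12-dinor-5β-drimane-6,8-dione
Product: 10 3α-hydroxy-8-methoxy-11,12-dinor-5α-drim-7-en-6-one
Conditions: HC(OMe)3, p-TsOH (cat.), MeOH, 50 °C; then NaOMe (cat., in excess over the acid), MeOH, 25 °C
Reagents that add atoms: trimethyl orthoformate, COC(OC)OC
Why: Acid-catalysed enol ether formation of the 1,3-dione is reversible and should place the methoxy group on the unhindered C8 oxygen (a C6 enol ether would clash with the C4 methyl groups), and methoxide then epimerizes C5 through the cross-conjugated dienolate to the more stable trans ring fusion (thermodynamic control).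

Step 8
Reactants: 10 3α-hydroxy-8-methoxy-11,12-dinor-5α-drim-7-en-6-one
Product: 11 8-methoxy-11,12-dinor-5α-drim-7-ene-3,6-dione
Conditions: Dess–Martin periodinane, CH2Cl2, 25 °C
Reagents that add atoms: none
Why: The Dess–Martin oxidation removes the C3 carbinol center, which has served as stereochemical relay, without touching the vinylogous ester.

Step 9
Reactants: 11 8-methoxy-11,12-dinor-5α-drim-7-ene-3,6-dione
Product: 13 3β-hydroxy-11,12-dinor-5α-drim-6-en-8-one, via enol-ether diol 12 (not isolated)
Conditions: LiAlH4, THF, 0 °C; then 1 M aq. HCl, THF, 25 °C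
Reagents that add atoms: water, O
Why: LiAlH4 reduces both ketones, the C3 ketone by axial attack from the α-face (the β-face is shielded by the axial methyl groups on C4 and C10) to set the equatorial 3β-alcohol, and acid then hydrolyses the enol ether and eliminates the C6 hydroxyl (Stork–Danheiser carbonyl transposition), which removes the C6 oxygen.

Step 10
Reactants: 13 3β-hydroxy-11,12-dinor-5α-drim-6-en-8-one
Product: 14 11-(benzyloxy)-3β-hydroxy-12-nor-5α,9βH-drim-6-en-8-one
Conditions: LiN(i-Pr)2 (2.3 equiv), THF, −78 °C; then BnOCH2Cl (1.05 equiv), −78 → −40 °C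
Reagents that add atoms: benzyl chloromethyl ether, ClCOCc1ccccc1
Why: Kinetic deprotonation gives the cross-conjugated lithium enolate at C9, the only α′ position, and its alkylation takes place on the α-face, anti to the axial C10 methyl group (stereoelectronically preferred axial attack), which sets C9 with C11 α, the lithium alkoxide at C3 being far less nucleophilic than the enolate at −78 °C.

Step 11
Reactants: 14 11-(benzyloxy)-3β-hydroxy-12-nor-5α,9βH-drim-6-en-8-one
Product: 15 11-(benzyloxy)-5α,9βH-drim-6-ene-3β,8β-diol
Conditions: MeLi, CeCl3, THF, −78 °C; then aq. NH4Cl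
Reagents that add atoms: methyllithium, [Li]C
Why: The methylcerium reagent adds 1,2 to the carbonyl group without enolizing C9, and attack from the α-face, which avoids the syn-axial C10 methyl group on the β-face, should set C8 with the hydroxyl β and the new methyl group (C12) α.

Step 12
Reactants: 15 11-(benzyloxy)-5α,9βH-drim-6-ene-3β,8β-diol
Product: 16 5α,9βH-drimane-3β,8β,11-triol
Conditions: H2 (1 atm), 10% Pd/C, EtOAc/EtOH, 25 °C
Reagents that add atoms: none
Why: Heterogeneous hydrogenation saturates the disubstituted C6=C7 alkene, which creates no stereocenter, and hydrogenolyses the benzyl ether in the same operation.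

Step 13
Reactants: 16 5α,9βH-drimane-3β,8β,11-triol; 17 7-hydroxy-2H-chromen-2-one (umbelliferone)
Product: 18 7-{[3β,8β-dihydroxy-5α,9βH-driman-11-yl]oxy}-2H-chromen-2-one
Conditions: PPh3, diisopropyl azodicarboxylate, THF, 0 → 40 °C
Reagents that add atoms: none
Why: The Mitsunobu etherification with the acidic phenol takes place only at the primary C11 alcohol, the neopentyl-type secondary C3 alcohol and the tertiary C8 alcohol being inert, and no stereocenter is involved.

Step 14
Reactants: 18 7-{[3β,8β-dihydroxy-5α,9βH-driman-11-yl]oxy}-2H-chromen-2-one; 19 2-methylpropanoyl chloride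
Product: 20 7-{[8β-hydroxy-3β-(2-methylpropanoyloxy)-5α,9βH-driman-11-yl]oxy}-2H-chromen-2-one (CNP0196184.1)
Conditions: pyridine, DMAP (cat.), CH2Cl2, 0 → 25 °C
Reagents that add atoms: none
Why: DMAP-catalysed acylation esterifies the equatorial secondary C3 alcohol, while the tertiary C8 alcohol is too hindered to react and the coumarin is unaffected.

**Compound list**

1 | 2,2-dimethylpent-4-enoic acid | C=CCC(C)(C)C(=O)O | starting material
2 | 3,3-dimethylhex-5-en-2-one | CC(=O)C(C)(C)CC=C | intermediate
3 | methyl (2E)-4-bromo-3-methylbut-2-enoate | COC(=O)/C=C(\C)CBr | starting material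
4 | methyl (2E)-3,7,7-trimethyl-6-oxodeca-2,9-dienoate | COC(=O)/C=C(\C)CCC(=O)C(C)(C)CC=C | intermediate
5 | methyl (2E,6R)-6-hydroxy-3,7,7-trimethyldeca-2,9-dienoate | COC(=O)/C=C(\C)CC[C@@H](O)C(C)(C)CC=C | intermediate
6 | (7R)-4-methyl-7-(2-methylpent-4-en-2-yl)-6,7-dihydrooxepin-2(5H)-one | O1[C@@H](C(C)(C)CC=C)CCC(C)=CC1=O | intermediate
7 | (7R)-4-methyl-7-(2-methyl-4-oxopentan-2-yl)-6,7-dihydrooxepin-2(5H)-one | O1[C@@H](C(C)(C)CC(C)=O)CCC(C)=CC1=O | intermediate
8 | 6-acetyl-5,7,7-trimethyl-2-oxabicyclo[3.2.2]nonan-3-one (bridged keto lactone; acetyl group on the side of the lactone bridge; carbinol center as in 7) | C1C(=O)O[C@@H]2CC[C@@]1(C)[C@H](C(C)=O)C2(C)C | intermediate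
9 | 3α-hydroxy-11,12-dinor-5β-drimane-6,8-dione (10β-methyl, cis ring fusion) | O[C@@H]1CC[C@@]2(C)[C@H](C(=O)CC(=O)C2)C1(C)C | intermediate
10 | 3α-hydroxy-8-methoxy-11,12-dinor-5α-drim-7-en-6-one (trans ring fusion) | O[C@@H]1CC[C@@]2(C)[C@@H](C(=O)C=C(OC)C2)C1(C)C | intermediate
11 | 8-methoxy-11,12-dinor-5α-drim-7-ene-3,6-dione | O=C1CC[C@@]2(C)[C@@H](C(=O)C=C(OC)C2)C1(C)C | intermediate
12 | 8-methoxy-11,12-dinor-5α-drim-7-ene-3β,6-diol (C6 epimers, immaterial) | O[C@H]1CC[C@@]2(C)[C@@H](C(O)C=C(OC)C2)C1(C)C | intermediate
13 | 3β-hydroxy-11,12-dinor-5α-drim-6-en-8-one | O[C@H]1CC[C@@]2(C)[C@@H](C=CC(=O)C2)C1(C)C | intermediate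
14 | 11-(benzyloxy)-3β-hydroxy-12-nor-5α,9βH-drim-6-en-8-one (C11 on the α-face) | O[C@H]1CC[C@@]2(C)[C@@H](C=CC(=O)[C@H]2COCc2ccccc2)C1(C)C | intermediate
15 | 11-(benzyloxy)-5α,9βH-drim-6-ene-3β,8β-diol (C12 methyl α, C11 α) | O[C@H]1CC[C@@]2(C)[C@@H](C=C[C@](C)(O)[C@H]2COCc2ccccc2)C1(C)C | intermediate
16 | 5α,9βH-drimane-3β,8β,11-triol (C12 methyl α, C11 α) | O[C@H]1CC[C@@]2(C)[C@@H](CC[C@](C)(O)[C@H]2CO)C1(C)C | intermediate
17 | 7-hydroxy-2H-chromen-2-one (umbelliferone) | Oc1ccc2ccc(=O)oc2c1 | starting material
18 | 7-{[3β,8β-dihydroxy-5α,9βH-driman-11-yl]oxy}-2H-chromen-2-one | O[C@H]1CC[C@@]2(C)[C@@H](CC[C@](C)(O)[C@H]2COc2ccc3ccc(=O)oc3c2)C1(C)C | intermediate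
19 | 2-methylpropanoyl chloride | CC(C)C(Cl)=O | starting material
20 | 7-{[8β-hydroxy-3β-(2-methylpropanoyloxy)-5α,9βH-driman-11-yl]oxy}-2H-chromen-2-one (CNP0196184.1) | CC(C)C(=O)O[C@H]1CC[C@@]2(C)[C@@H](CC[C@](C)(O)[C@H]2COc2ccc3ccc(=O)oc3c2)C1(C)C | target

**Total step count:** 14

**Longest linear sequence:** 14 steps (from 1; 3, 17 and 19 enter as commercial reactants)

**Steps most likely to fail**

Step 6 (key step). What may go wrong: the kinetically favoured C7 enolate may take over the lactone acyl group before the bridged Michael closure (ring expansion instead of bicyclization), or the Michael closure may be too slow and reversible. The fallback sets out from 7 and comes back at 9, forming the two bonds in separate operations. Compound 7 is treated with Me3SiI and (Me3Si)2NH in CH2Cl2 (−20 → 25 °C); the silyl enol ethers equilibrate and only the C5 enol ether can reach C10 in an intramolecular Mukaiyama–Michael addition, so aqueous work-up gives isolated 8. Compound 8 has no Michael acceptor left and is closed to 9 by KOt-Bu in t-BuOH (Dieckmann-type attack of C7 on the lactone carbonyl). No compound outside the list is made.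

Step 4. What may go wrong: the alkoxide may rest as the tetrahydrofuran formed by oxa-Michael addition, or oligomerize, instead of closing the seven-membered ring. The fallback sets out from 5 and comes back at 6. Saponification (LiOH, THF/H2O) gives (2E,6R)-6-hydroxy-3,7,7-trimethyldeca-2,9-dienoic acid F1. Sensitized irradiation (300 nm, acetophenone, MeCN) establishes an E/Z mixture that contains (2Z,6R)-6-hydroxy-3,7,7-trimethyldeca-2,9-dienoic acid F2. Yamaguchi lactonization (2,4,6-trichlorobenzoyl chloride, Et3N; then DMAP, toluene, high dilution, 80 °C) converts only F2 into 6, and recovered F1 is irradiated again.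

Step 11. What may go wrong: poor facial selectivity of the methyl transfer, because the axial C9 substituent shields the α-face that the C10 methyl group leaves open. The fallback sets out from 13 and comes back at 16; C11 is introduced as an sp2 carbon so that C9 carries no axial group during the addition. Claisen formylation of 13 (HCO2Et, NaH, THF) gives 3β,11-dihydroxy-12-nor-5α-drima-6,9(11)-dien-8-one F3. O-Benzylation (BnBr, K2CO3, acetone) gives (E)-11-(benzyloxy)-3β-hydroxy-12-nor-5α-drima-6,9(11)-dien-8-one F4. MeLi/CeCl3 (THF, −78 °C) adds from the α-face to give (E)-11-(benzyloxy)-5α-drima-6,9(11)-diene-3β,8β-diol F5. Hydroxyl-directed hydrogenation with [Ir(cod)(PCy3)(py)]PF6 and H2 in CH2Cl2 delivers hydrogen to C9 (and to C6=C7) from the face of the 8β-hydroxyl and gives 11-(benzyloxy)-5α,9βH-drimane-3β,8β-diol F6 with C11 α. Hydrogenolysis (H2, Pd/C) then gives 16.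

**Further compounds**

F0 | step 6 | none | none
F1 | step 4 | (2E,6R)-6-hydroxy-3,7,7-trimethyldeca-2,9-dienoic acid | OC(=O)/C=C(\C)CC[C@@H](O)C(C)(C)CC=C
F2 | step 4 | (2Z,6R)-6-hydroxy-3,7,7-trimethyldeca-2,9-dienoic acid | OC(=O)/C=C(/C)CC[C@@H](O)C(C)(C)CC=C
F3 | step 11 | 3β,11-dihydroxy-12-nor-5α-drima-6,9(11)-dien-8-one | O[C@H]1CC[C@@]2(C)[C@@H](C=CC(=O)/C2=C\O)C1(C)C
F4 | step 11 | (E)-11-(benzyloxy)-3β-hydroxy-12-nor-5α-drima-6,9(11)-dien-8-one | O[C@H]1CC[C@@]2(C)[C@@H](C=CC(=O)/C2=C/OCc2ccccc2)C1(C)C
F5 | step 11 | (E)-11-(benzyloxy)-5α-drima-6,9(11)-diene-3β,8β-diol | O[C@H]1CC[C@@]2(C)[C@@H](C=C[C@](C)(O)/C2=C/OCc2ccccc2)C1(C)C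
F6 | step 11 | 11-(benzyloxy)-5α,9βH-drimane-3β,8β-diol | O[C@H]1CC[C@@]2(C)[C@@H](CC[C@](C)(O)[C@H]2COCc2ccccc2)C1(C)C
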